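**Retrosynthetic overview**

1. Feature: C2 of ring C carries H, O1 and ring B. In the open form (ring A–O1–CH2–ring B) it is a benzylic ether C–H bond six atoms from C3, so C2–C3 is cut back to a carbenoid at C3 (diazoketone on ring A) and an O-benzyl ether.
2. Ring order: rings A and B are bought as arenes. Ring C is the only ring made, by the carbenoid C–H insertion, which also sets C2, the only stereocentre.
3. The diazoketone comes from the methyl ketone by detrifluoroacetylative diazo transfer. The methyl ketone comes from the chelated phenol of bis-TIPS 2',4',6'-trihydroxyacetophenone and the ring B benzyl bromide.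
4. Ring B comes from 3-bromo-4-hydroxybenzaldehyde by O-allylation, Claisen rearrangement, O-methylation, cross-metathesis (prenyl) and Sonogashira coupling with 2-methylbut-3-yn-2-ol. The aryl bromide is used up before ring C exists, because a flavanone loses its C2 configuration by retro-oxa-Michael opening under basic coupling conditions.
5. After the key step only neutral steps remain: Z-selective semihydrogenation of the alkyne and buffered fluoride removal of all three silyl groups.

Key step: step 12

The enantiomer of Rh2(PTTL)4 is chosen to deliver the (2S) product; the sense of induction is checked in the first run.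

**Route**

Step 1
Reactants: 1 3-bromo-4-hydroxybenzaldehyde; 2 allyl bromide
Product: 3 4-(allyloxy)-3-bromobenzaldehyde
Conditions: K2CO3, DMF, rt
Reagents that add atoms: none
Why: Williamson ether synthesis, the phenoxide displacing bromide from the allylic halide while aldehyde and aryl bromide stay inert.

Step 2
Reactants: 3 4-(allyloxy)-3-bromobenzaldehyde
Product: 4 3-allyl-5-bromo-4-hydroxybenzaldehyde
Conditions: N,N-diethylaniline, 200 °C, sealed tube
Reagents that add atoms: none
Why: Aromatic Claisen rearrangement ([3,3]-sigmatropic shift) should deliver the allyl group to the only unsubstituted ortho carbon, and tautomerisation restores the phenol.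

Step 3
Reactants: 4 3-allyl-5-bromo-4-hydroxybenzaldehyde
Product: 5 3-allyl-5-bromo-4-methoxybenzaldehyde
Conditions: MeI, K2CO3, DMF, rt
Reagents that add atoms: iodomethane, CI
Why: Williamson O-methylation of the phenoxide, whose acidity is raised by the para formyl group, with the small electrophile MeI.

Step 4
Reactants: 5 3-allyl-5-bromo-4-methoxybenzaldehyde
Product: 6 3-bromo-4-methoxy-5-(3-methylbut-2-en-1-yl)benzaldehyde
Conditions: 2-methylbut-2-ene (excess), second-generation Grubbs catalyst RuCl2(=CHPh)(SIMes)(PCy3) (3 mol %), CH2Cl2, 40 °C, sealed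
Reagents that add atoms: 2-methylbut-2-ene, CC=C(C)C
Why: Olefin cross-metathesis of the terminal allyl alkene with excess 2-methylbut-2-ene should transfer the isopropylidene unit with loss of propene, the trisubstituted product alkene being inert to further metathesis.

Step 5
Reactants: 6 3-bromo-4-methoxy-5-(3-methylbut-2-en-1-yl)benzaldehyde; 7 2-methylbut-3-yn-2-ol
Product: 8 3-(3-hydroxy-3-methylbut-1-yn-1-yl)-4-methoxy-5-(3-methylbut-2-en-1-yl)benzaldehyde
Conditions: Pd(PPh3)2Cl2 (3 mol %), CuI (5 mol %), Et3N, DMF, 70 °C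
Reagents that add atoms: none
Why: Sonogashira coupling of the aryl bromide with the terminal alkyne, which tolerates the free tertiary alcohol, the aldehyde and the trisubstituted alkene.

Step 6
Reactants: 8 3-(3-hydroxy-3-methylbut-1-yn-1-yl)-4-methoxy-5-(3-methylbut-2-en-1-yl)benzaldehyde
Product: 9 4-methoxy-3-(3-methylbut-2-en-1-yl)-5-[3-methyl-3-(triethylsilyloxy)but-1-yn-1-yl]benzaldehyde
Conditions: Et3SiOTf, 2,6-lutidine, CH2Cl2, −78 to 0 °C
Reagents that add atoms: triethylsilyl trifluoromethanesulfonate, CC[Si](CC)(CC)OS(=O)(=O)C(F)(F)F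
Why: Silylation of the tertiary propargylic alcohol with a silyl triflate, done at the stage of a non-enolisable aldehyde so that no silyl enol ether can form; the ether masks the hydroxyl against O–H insertion in step 12.

Step 7
Reactants: 9 4-methoxy-3-(3-methylbut-2-en-1-yl)-5-[3-methyl-3-(triethylsilyloxy)but-1-yn-1-yl]benzaldehyde
Product: 10 {4-methoxy-3-(3-methylbut-2-en-1-yl)-5-[3-methyl-3-(triethylsilyloxy)but-1-yn-1-yl]phenyl}methanol
Conditions: NaBH4, MeOH, 0 °C
Reagents that add atoms: none
Why: Borohydride reduction of the aldehyde to the benzylic alcohol, which leaves alkyne, alkene and the tertiary silyl ether untouched.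

Step 8
Reactants: 10 {4-methoxy-3-(3-methylbut-2-en-1-yl)-5-[3-methyl-3-(triethylsilyloxy)but-1-yn-1-yl]phenyl}methanol
Product: 11 5-(bromomethyl)-2-methoxy-1-(3-methylbut-2-en-1-yl)-3-[3-methyl-3-(triethylsilyloxy)but-1-yn-1-yl]benzene
Conditions: CBr4, PPh3, CH2Cl2, 0 °C; used at once
Reagents that add atoms: carbon tetrabromide, BrC(Br)(Br)Br
Why: Appel bromination of the primary benzylic alcohol under neutral conditions, so that no HBr reaches the prenyl alkene or the silyl ether.

Step 9
Reactants: 12 2',4',6'-trihydroxyacetophenone (dried)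
Product: 13 1-[2-hydroxy-4,6-bis(triisopropylsilyloxy)phenyl]ethan-1-one
Conditions: iPr3SiCl (2.1 equiv), imidazole, DMF, 0 °C to rt
Reagents that add atoms: triisopropylsilyl chloride, CC(C)[Si](Cl)(C(C)C)C(C)C
Why: Selective phenol silylation, in which the 4-OH and one of the two equivalent ortho hydroxyls react while the last hydroxyl stays free because it is held in a hydrogen bond to the acetyl carbonyl.

Step 10
Reactants: 11 5-(bromomethyl)-2-methoxy-1-(3-methylbut-2-en-1-yl)-3-[3-methyl-3-(triethylsilyloxy)but-1-yn-1-yl]benzene; 13 1-[2-hydroxy-4,6-bis(triisopropylsilyloxy)phenyl]ethan-1-one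
Product: 14 1-[2-({4-methoxy-3-(3-methylbut-2-en-1-yl)-5-[3-methyl-3-(triethylsilyloxy)but-1-yn-1-yl]phenyl}methoxy)-4,6-bis(triisopropylsilyloxy)phenyl]ethan-1-one
Conditions: K2CO3, Bu4NI (cat.), acetone, 50 °C
Reagents that add atoms: none
Why: Williamson etherification of the chelated phenol with the reactive benzylic bromide, the hindered triisopropylsilyl aryl ethers being chosen to resist carbonate and silyl scrambling.

Step 11
Reactants: 14 1-[2-({4-methoxy-3-(3-methylbut-2-en-1-yl)-5-[3-methyl-3-(triethylsilyloxy)but-1-yn-1-yl]phenyl}methoxy)-4,6-bis(triisopropylsilyloxy)phenyl]ethan-1-one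
Product: 16 2-diazo-1-[2-({4-methoxy-3-(3-methylbut-2-en-1-yl)-5-[3-methyl-3-(triethylsilyloxy)but-1-yn-1-yl]phenyl}methoxy)-4,6-bis(triisopropylsilyloxy)phenyl]ethan-1-one, via trifluoroacetylated ketone 15 (not isolated)
Conditions: LiN(SiMe3)2, THF, −78 °C; CF3CO2CH2CF3, −78 °C; aq. NH4Cl, crude 15 not purified; then MsN3, Et3N, H2O, MeCN, rt
Reagents that add atoms: 2,2,2-trifluoroethyl trifluoroacetate, FC(F)(F)COC(=O)C(F)(F)F (trifluoroacetyl group of 15 only); methanesulfonyl azide, CS(=O)(=O)N=[N+]=[N-] (the two diazo nitrogens)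
Why: Detrifluoroacetylative diazo transfer, in which Claisen condensation of the kinetic lithium enolate activates the methyl ketone as a 1,3-diketone, the sulfonyl azide transfers N2 to the central carbon and the trifluoroacetyl group leaves as the N-acylsulfonamide.

Step 12
Reactants: 16 2-diazo-1-[2-({4-methoxy-3-(3-methylbut-2-en-1-yl)-5-[3-methyl-3-(triethylsilyloxy)but-1-yn-1-yl]phenyl}methoxy)-4,6-bis(triisopropylsilyloxy)phenyl]ethan-1-one
Product: 17 (2S)-2-{4-methoxy-3-(3-methylbut-2-en-1-yl)-5-[3-methyl-3-(triethylsilyloxy)but-1-yn-1-yl]phenyl}-5,7-bis(triisopropylsilyloxy)-2,3-dihydro-4H-chromen-4-one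
Conditions: Rh2(PTTL)4, dirhodium tetrakis[N-phthaloyl-tert-leucinate] (2 mol %, as whichever enantiomer delivers the (2S) product), CH2Cl2, 0 °C, slow addition of 16 at high dilution
Reagents that add atoms: none
Why: Rh2(PTTL)4 expels N2 from 16 to give an electrophilic rhodium carbenoid at C3, which inserts into the benzylic ether C2–H bond through a concerted, asynchronous three-centre transition state with hydride-transfer character, forming C2–C3. The closest known reaction type is the enantioselective intramolecular C–H insertion of ortho-alkoxyaryl α-diazoketones to 2-substituted chroman-4-ones under chiral tetracarboxylates of divalent rhodium. Ring C is closed as a six-membered ring by 1,6-C–H insertion; a five-membered closure is not available because the atom that would be attacked is O1, which carries no hydrogen. C2, the only stereocentre, is set by the catalyst alone: the chiral pocket of the four phthalimido tert-leucinate ligands selects one of the two enantiotopic benzylic hydrogens, and later steps use no base that could open ring C. The step needs C–H insertion to win over attack of the carbenoid on O1 (oxonium ylide, then [1,2]-benzyl shift to a benzofuran-3-one), over reaction with the prenyl alkene, the alkyne or ring B, and over carbene dimerisation. The substrate should secure this because the C2–H bond is activated by O1 and by the electron-rich ring B, the lone pairs of O1 are delocalised into ring A and the bulky carboxylates disfavour ylide formation, the alkene and alkyne sit meta on ring B where only a strained metacyclophane could form, every hydroxyl is silylated, and slow addition suppresses bimolecular paths.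

Step 13
Reactants: 17 (2S)-2-{4-methoxy-3-(3-methylbut-2-en-1-yl)-5-[3-methyl-3-(triethylsilyloxy)but-1-yn-1-yl]phenyl}-5,7-bis(triisopropylsilyloxy)-2,3-dihydro-4H-chromen-4-one
Product: 18 (2S)-2-{4-methoxy-3-(3-methylbut-2-en-1-yl)-5-[(1Z)-3-methyl-3-(triethylsilyloxy)but-1-en-1-yl]phenyl}-5,7-bis(triisopropylsilyloxy)-2,3-dihydro-4H-chromen-4-one
Conditions: H2 (1 atm), Pd/CaCO3 poisoned with Pb(OAc)2, quinoline, EtOAc, rt, stopped at one equivalent of H2
Reagents that add atoms: none
Why: Lindlar semihydrogenation, in which syn delivery of H2 on poisoned palladium should give the Z-alkene while the trisubstituted prenyl alkene, the aryl ketone and the benzylic C2–O1 bond are not reduced and the neutral medium leaves C2 untouched.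

Step 14
Reactants: 18 (2S)-2-{4-methoxy-3-(3-methylbut-2-en-1-yl)-5-[(1Z)-3-methyl-3-(triethylsilyloxy)but-1-en-1-yl]phenyl}-5,7-bis(triisopropylsilyloxy)-2,3-dihydro-4H-chromen-4-one
Product: 19 (2S)-5,7-dihydroxy-2-{3-[(1Z)-3-hydroxy-3-methylbut-1-en-1-yl]-4-methoxy-5-(3-methylbut-2-en-1-yl)phenyl}-2,3-dihydro-4H-chromen-4-one (CNP0223123.2)
Conditions: Bu4NF, AcOH (1:1), THF, 0 °C to rt
Reagents that add atoms: none
Why: Fluoride desilylation of the two aryl silyl ethers and the tertiary silyl ether, buffered with acetic acid so that no free phenoxide can open ring C by retro-oxa-Michael reaction and no strong acid can ionise the tertiary allylic alcohol.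

**Compound list**

1 | 3-bromo-4-hydroxybenzaldehyde | O=Cc1ccc(O)c(Br)c1 | starting material
2 | allyl bromide | C=CCBr | starting material
3 | 4-(allyloxy)-3-bromobenzaldehyde | O=Cc1ccc(OCC=C)c(Br)c1 | intermediate
4 | 3-allyl-5-bromo-4-hydroxybenzaldehyde | O=Cc1cc(Br)c(O)c(CC=C)c1 | intermediate
5 | 3-allyl-5-bromo-4-methoxybenzaldehyde | COc1c(Br)cc(C=O)cc1CC=C | intermediate
6 | 3-bromo-4-methoxy-5-(3-methylbut-2-en-1-yl)benzaldehyde | COc1c(Br)cc(C=O)cc1CC=C(C)C | intermediate
7 | 2-methylbut-3-yn-2-ol | CC(C)(O)C#C | starting material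
8 | 3-(3-hydroxy-3-methylbut-1-yn-1-yl)-4-methoxy-5-(3-methylbut-2-en-1-yl)benzaldehyde | COc1c(C#CC(C)(C)O)cc(C=O)cc1CC=C(C)C | intermediate
9 | 4-methoxy-3-(3-methylbut-2-en-1-yl)-5-[3-methyl-3-(triethylsilyloxy)but-1-yn-1-yl]benzaldehyde | COc1c(C#CC(C)(C)O[Si](CC)(CC)CC)cc(C=O)cc1CC=C(C)C | intermediate
10 | {4-methoxy-3-(3-methylbut-2-en-1-yl)-5-[3-methyl-3-(triethylsilyloxy)but-1-yn-1-yl]phenyl}methanol | COc1c(C#CC(C)(C)O[Si](CC)(CC)CC)cc(CO)cc1CC=C(C)C | intermediate
11 | 5-(bromomethyl)-2-methoxy-1-(3-methylbut-2-en-1-yl)-3-[3-methyl-3-(triethylsilyloxy)but-1-yn-1-yl]benzene | COc1c(C#CC(C)(C)O[Si](CC)(CC)CC)cc(CBr)cc1CC=C(C)C | intermediate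
12 | 2',4',6'-trihydroxyacetophenone | CC(=O)c1c(O)cc(O)cc1O | starting material
13 | 1-[2-hydroxy-4,6-bis(triisopropylsilyloxy)phenyl]ethan-1-one | CC(=O)c1c(O)cc(O[Si](C(C)C)(C(C)C)C(C)C)cc1O[Si](C(C)C)(C(C)C)C(C)C | intermediate
14 | 1-[2-({4-methoxy-3-(3-methylbut-2-en-1-yl)-5-[3-methyl-3-(triethylsilyloxy)but-1-yn-1-yl]phenyl}methoxy)-4,6-bis(triisopropylsilyloxy)phenyl]ethan-1-one | COc1c(C#CC(C)(C)O[Si](CC)(CC)CC)cc(COc2cc(O[Si](C(C)C)(C(C)C)C(C)C)cc(O[Si](C(C)C)(C(C)C)C(C)C)c2C(C)=O)cc1CC=C(C)C | intermediate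
15 | 4,4,4-trifluoro-1-[2-({4-methoxy-3-(3-methylbut-2-en-1-yl)-5-[3-methyl-3-(triethylsilyloxy)but-1-yn-1-yl]phenyl}methoxy)-4,6-bis(triisopropylsilyloxy)phenyl]butane-1,3-dione | COc1c(C#CC(C)(C)O[Si](CC)(CC)CC)cc(COc2cc(O[Si](C(C)C)(C(C)C)C(C)C)cc(O[Si](C(C)C)(C(C)C)C(C)C)c2C(=O)CC(=O)C(F)(F)F)cc1CC=C(C)C | intermediate (not isolated)
16 | 2-diazo-1-[2-({4-methoxy-3-(3-methylbut-2-en-1-yl)-5-[3-methyl-3-(triethylsilyloxy)but-1-yn-1-yl]phenyl}methoxy)-4,6-bis(triisopropylsilyloxy)phenyl]ethan-1-one | COc1c(C#CC(C)(C)O[Si](CC)(CC)CC)cc(COc2cc(O[Si](C(C)C)(C(C)C)C(C)C)cc(O[Si](C(C)C)(C(C)C)C(C)C)c2C(=O)C=[N+]=[N-])cc1CC=C(C)C | intermediate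
17 | (2S)-2-{4-methoxy-3-(3-methylbut-2-en-1-yl)-5-[3-methyl-3-(triethylsilyloxy)but-1-yn-1-yl]phenyl}-5,7-bis(triisopropylsilyloxy)-2,3-dihydro-4H-chromen-4-one | COc1c(C#CC(C)(C)O[Si](CC)(CC)CC)cc([C@@H]2CC(=O)c3c(O[Si](C(C)C)(C(C)C)C(C)C)cc(O[Si](C(C)C)(C(C)C)C(C)C)cc3O2)cc1CC=C(C)C | intermediate
18 | (2S)-2-{4-methoxy-3-(3-methylbut-2-en-1-yl)-5-[(1Z)-3-methyl-3-(triethylsilyloxy)but-1-en-1-yl]phenyl}-5,7-bis(triisopropylsilyloxy)-2,3-dihydro-4H-chromen-4-one | COc1c(/C=C\C(C)(C)O[Si](CC)(CC)CC)cc([C@@H]2CC(=O)c3c(O[Si](C(C)C)(C(C)C)C(C)C)cc(O[Si](C(C)C)(C(C)C)C(C)C)cc3O2)cc1CC=C(C)C | intermediate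
19 | (2S)-5,7-dihydroxy-2-{3-[(1Z)-3-hydroxy-3-methylbut-1-en-1-yl]-4-methoxy-5-(3-methylbut-2-en-1-yl)phenyl}-2,3-dihydro-4H-chromen-4-one | COc1c(/C=C\C(C)(C)O)cc([C@@H]2CC(=O)c3c(O)cc(O)cc3O2)cc1CC=C(C)C | target

**Step count**

Total: 14 steps. Longest linear sequence: 13 steps (steps 1 to 8, then 10 to 14).

**Steps most likely to fail**

Step 12. The carbenoid may be captured by the lone pair of O1 and go on by benzyl migration instead of inserting into C2–H, or the catalyst may discriminate the two enantiotopic hydrogens poorly. The fallback sets out from 9 and 13 and returns at 17. Double deprotonation of 13 with LiN(SiMe3)2 (THF, −78 °C) and aldol addition to aldehyde 9 should give the racemic β-hydroxy ketone F1. Mitsunobu cyclodehydration (PPh3, DIAD, THF, 0 °C) should close ring C through the O1–C2 bond and give the racemic flavanone F2. Kinetic resolution by asymmetric transfer hydrogenation with RuCl[(R,R)-TsDPEN](p-cymene) and HCO2H/Et3N is expected to reduce the (2R)-enantiomer to the cis-(2R,4R)-flavan-4-ol F3 and to leave the (2S)-flavanone 17, which is separated by chromatography. The matched enantiomer of the catalyst is to be confirmed on the racemate.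

Step 11. Enolisation next to the ortho silyl ether may cause silyl migration to the enolate oxygen, or the hindered enolate may be acylated incompletely. The fallback sets out from 14 and returns at 16 and uses no strong base. Heating 14 with N,N-dimethylformamide dimethyl acetal (neat, 100 °C) should give the enaminone F4. Diazo transfer with MsN3 (MeCN, rt) then proceeds by cycloaddition of the sulfonyl azide to the enamine double bond and fragmentation of the triazoline, which should give 16 and an N-sulfonylformamidine.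

Step 13. Hydrogen uptake at the alkyne, which is flanked by the ortho methoxy group and the silyloxy-bearing quaternary carbon, may be slow, and over-reduction or Z-to-E isomerisation on palladium may follow. The fallback sets out from 17 and returns at 19. Buffered desilylation (Bu4NF, AcOH, THF) carried out first should give the alkynyl triol F5. Its less hindered arylpropargylic alcohol is then reduced to the Z-alkene with Zn dust activated with Cu(OAc)2 and AgNO3 in MeOH/H2O (Boland reduction), which does not over-reduce, to give 19 directly.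

**Further compounds**

F1 | step 12 | 3-hydroxy-1-[2-hydroxy-4,6-bis(triisopropylsilyloxy)phenyl]-3-{4-methoxy-3-(3-methylbut-2-en-1-yl)-5-[3-methyl-3-(triethylsilyloxy)but-1-yn-1-yl]phenyl}propan-1-one (racemic) | COc1c(C#CC(C)(C)O[Si](CC)(CC)CC)cc(C(O)CC(=O)c2c(O)cc(O[Si](C(C)C)(C(C)C)C(C)C)cc2O[Si](C(C)C)(C(C)C)C(C)C)cc1CC=C(C)C
F2 | step 12 | racemic 2-{4-methoxy-3-(3-methylbut-2-en-1-yl)-5-[3-methyl-3-(triethylsilyloxy)but-1-yn-1-yl]phenyl}-5,7-bis(triisopropylsilyloxy)-2,3-dihydro-4H-chromen-4-one | COc1c(C#CC(C)(C)O[Si](CC)(CC)CC)cc(C2CC(=O)c3c(O[Si](C(C)C)(C(C)C)C(C)C)cc(O[Si](C(C)C)(C(C)C)C(C)C)cc3O2)cc1CC=C(C)C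
F3 | step 12 | (2R,4R)-2-{4-methoxy-3-(3-methylbut-2-en-1-yl)-5-[3-methyl-3-(triethylsilyloxy)but-1-yn-1-yl]phenyl}-5,7-bis(triisopropylsilyloxy)-3,4-dihydro-2H-chromen-4-ol | COc1c(C#CC(C)(C)O[Si](CC)(CC)CC)cc([C@H]2C[C@@H](O)c3c(O[Si](C(C)C)(C(C)C)C(C)C)cc(O[Si](C(C)C)(C(C)C)C(C)C)cc3O2)cc1CC=C(C)C
F4 | step 11 | (2E)-3-(dimethylamino)-1-[2-({4-methoxy-3-(3-methylbut-2-en-1-yl)-5-[3-methyl-3-(triethylsilyloxy)but-1-yn-1-yl]phenyl}methoxy)-4,6-bis(triisopropylsilyloxy)phenyl]prop-2-en-1-one | COc1c(C#CC(C)(C)O[Si](CC)(CC)CC)cc(COc2cc(O[Si](C(C)C)(C(C)C)C(C)C)cc(O[Si](C(C)C)(C(C)C)C(C)C)c2C(=O)/C=C/N(C)C)cc1CC=C(C)C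
F5 | step 13 | (2S)-5,7-dihydroxy-2-[3-(3-hydroxy-3-methylbut-1-yn-1-yl)-4-methoxy-5-(3-methylbut-2-en-1-yl)phenyl]-2,3-dihydro-4H-chromen-4-one | COc1c(C#CC(C)(C)O)cc([C@@H]2CC(=O)c3c(O)cc(O)cc3O2)cc1CC=C(C)C
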